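Conventions: geranyl = (2E)-3,7-dimethylocta-2,6-dien-1-yl; TIPSO, TBSO, TESO, TMSO and MOMO are the triisopropylsilyloxy, tert-butyldimethylsilyloxy, triethylsilyloxy, trimethylsilyloxy and methoxymethoxy groups. Flavanone numbering (O1, C2–C4, C4a, C5–C8, C8a, ring B primed) is used for all intermediates.

## Analysis of the target

The target 35 is a (2S)-flavanone: a chroman-4-one (rings A and C) with a 4-hydroxyphenyl ring B on C2. Ring A is substituted on five of its six carbons: O1 on C8a, a C-geranyl group on C8, a geranyl ether on C7, hydrogen on C6, a free hydroxyl on C5 (chelated to the C4 carbonyl), and C4a. C2 is the only stereocenter. It is benzylic, carries the para-oxygenated aryl group and is β to the carbonyl through O1, so it is lost by retro-oxa-Michael ring opening under base and by ionisation under acid. The two geranyl chains contain four trisubstituted alkenes, which exclude hydrogenolysis, strong acid and electrophilic oxidants. The allyl aryl ether on C7 can rearrange on heating and is cleaved by Lewis acids, so it has to be made last. The hard part is ring A: the three oxygens of a phloroglucinol core must end in three different states, and the geranyl group must stand on C8 and not on C6, a choice that phloroglucinol-based routes make only when ring C closes, and then without control. The plan therefore builds the ring C8a–C8–C7–C6–C5–C4a from a four-carbon and a two-carbon piece, so that connectivity fixes every position and the only free hydroxyl of the new ring sits on C8a, between the geranyl group and the chain that becomes C4–C3–C2.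

## Retrosynthetic reasoning

**O7–geranyl ether.** The first cut is the bond between O7 and the allylic carbon of the geranyl ether, giving triol 33 and geraniol 34. It comes first because an allyl aryl ether would survive neither the heat of the ring A construction nor acidic desilylation. In 33 the three hydroxyls differ in acidity (O7–H para to the carbonyl, O5–H chelated, O4′–H an ordinary phenol), so a neutral redox etherification has to pick O7 without base that would endanger C2.

**Phenol protection and oxidation level of C4.** Triol 33 is traced to its tris-silyl ether 32, the carbonyl of 32 to carbinol 31, and 31 to its silyl ether 30. Keeping C4 as a protected alcohol until ring C is closed removes the β-elimination and enolisation pathways of a β-aryloxy ketone. It also makes the C4 configuration irrelevant, since both epimers converge on oxidation.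

**O1–C2 bond.** Ring C of 30 is opened between O1 and C2 to the phenol alcohol 29, which comes from the silyl ether 28. The forward reaction is an intramolecular Mitsunobu displacement with inversion, so the open-chain carbinol must be (R). Because 29 has a single free phenol, on C8a, closure cannot give a 6-geranyl isomer. The C2 oxygen carries TES and the C4 oxygen TBS so that they are released in that order.

**Ring A.** Phenol 28 is cut at C8–C8a, C6–C7 and C8a–C4a into cyclobutenone 15 and siloxyalkyne 23. These cuts put the geranyl group and O7 in the alkyne, and C8a, C6, C5 (with O5) and C4a (with the side chain) in the four-membered ring. Each substituent position is then decided by which atoms are bonded in the partners, not by a selectivity between similar ring positions. The forward reaction must open the cyclobutenone at a temperature that the siloxyalkyne and five silyl ethers survive, join ketene and alkyne in one orientation, and aromatise.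

**Four-membered ring.** Cyclobutenone 15 is cut at C8a–C6 and C5–C4a into ketene 14, generated from acid 9, and silyloxyethyne 12. The cycloaddition must place the silyloxy group on C5 and leave the side chain on the sp3 carbon C4a, whose hydrogen is needed later for aromatisation.

**Chain and stereocenter.** Acid 9 goes back through ester 8, alcohol 7 and ketone 6 to aldol product 5, which is cut at C2–C3 into aldehyde 2 and diene 3; 2 comes from 1. The aldol sets the only stereocenter under catalyst control. Silylating the carbinol before the ketone is reduced tells the two oxygens apart without any selective protection.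

**Alkynes.** Siloxyalkyne 23 comes from enyne 20 by oxidation of its acetylide to the ynolate and O-silylation; 20 comes from silane 19, and 19 from alkyne 16 and geranyl bromide 17 by substitution at the primary allylic carbon, which keeps the (E)-alkene. An ester-homologation route to the ynolate is not used, because it would need a β,γ-unsaturated ester whose acidic α-protons and skipped diene would not survive the strongly basic rearrangement. Ynol ether 12 comes from acetylide 10 by the same oxidation.

## Alternatives that were turned down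

**Alternative 1:** The disconnection is the aryl C8a–O1 bond of the protected flavanone A1, (2S)-8-geranyl-5,7-bis(MOMO)-2-[4-(MOMO)phenyl]chroman-4-one. Its precursor is the open-chain β-hydroxy ketone A2, (3S)-1-[2-fluoro-3-geranyl-4,6-bis(MOMO)phenyl]-3-hydroxy-3-[4-(MOMO)phenyl]propan-1-one, in which fluorine marks C8a. In the forward step base forms the secondary alkoxide of A2, which displaces fluoride ortho to the ketone and closes ring C with retention at C2.
- For: every reaction is of a known type. The stereocenter, set by an asymmetric aldol, is never a leaving-group carbon, which is a real advantage over the Mitsunobu closure of the chosen route. The fluorine decides 8- against 6-geranyl.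
- Against: A2 needs an arene in which acyl and geranyl groups flank the fluorine while the carbon between the two MOMO groups stays unsubstituted. That carbon is the one directed metalation attacks first, so regiocontrol is only moved into the arene synthesis. The ring is a weak acceptor for nucleophilic aromatic substitution, since two alkoxy donors feed the activating ketone. Under the forcing basic conditions the alkoxide of a β-hydroxy ketone also undergoes retro-aldol cleavage and E1cB loss of water followed by unselective oxa-Michael reclosure, which erodes enantiomeric purity. Removing three MOM groups needs acid next to a geranyl chain.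
- Comparison: this route is shorter and better precedented. The chosen route gives up precedent in one step and in return takes the substitution pattern from connectivity and closes ring C under neutral conditions with C4 masked.

**Alternative 2:** The disconnection is the C4a–C5 bond of ring A in A3, (2S)-8-geranyl-5,7-dihydroxy-2-[4-(TIPSO)phenyl]chroman-4-one. Its precursor is the dihydropyranone A4, methyl (6E)-7,11-dimethyl-3-oxo-4-[(2S)-4-oxo-2-[4-(TIPSO)phenyl]-3,4-dihydro-2H-pyran-6-yl]dodeca-6,10-dienoate. In the forward step a non-nucleophilic base forms the extended enolate of the side chain; C4a, the α-carbon of the vinylogous ester, attacks the methyl ester, methanol is lost, and the triketone tautomerises to the arene.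
- For: the step is biomimetic. Ring A appears with both hydroxyls free and the geranyl group fixed at C8 by its place in the chain, and the stereocenter can be set early by a catalytic hetero-Diels–Alder reaction. After A3 only one etherification and one desilylation remain, so on step count after the key step it is stronger than the chosen route.
- Against: the chain has three competing acidic sites. The most acidic one, the methylene between ketone and ester, gives an enolate that cannot close ring A but can attack the ring carbonyl or be O-acylated. The productive dienolate needs deprotonation at C8 next to the geranyl group. C2 sits β to the enone oxygen, so base can open ring C by β-elimination and racemise it. Assembling the C-geranylated tricarbonyl chain on the pyranone is itself a multi-step problem.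
- Comparison: the alternative relies on strong base and an ambident polyanion, the chosen key step on heat alone, with no regiochemical choice inside the ring-forming event.

**Alternative 3:** The disconnection is the C3=C4 bond of the 2H-chromene A5, (2S)-4-(TBSO)-2-[4-(TBSO)phenyl]-8-geranyl-7-(geranyloxy)-5-(MOMO)-2H-chromene. Its precursor is the aryl ether A6, tert-butyl({1-[2-({(1S)-1-[4-(TBSO)phenyl]prop-2-en-1-yl}oxy)-3-geranyl-4-(geranyloxy)-6-(MOMO)phenyl]ethenyl}oxy)dimethylsilane, whose O1–C2 bond would come from an iridium-catalysed asymmetric allylic etherification. In the forward step the second-generation Grubbs catalyst, RuCl2(=CHPh)(PCy3)(H2IMes), loads on the terminal vinyl group of A6 and closes onto the 1,1-disubstituted silyl enol ether with loss of ethylene; hydrolysis of the enol ether would then give the ketone.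
- For: C2 is set by a catalytic reaction of high expected selectivity and is not an ionisable leaving-group centre, which is stronger than the Mitsunobu step of the chosen route. The geranyl ether and a differentiated O5 are already present, so few steps follow.
- Against: ring A must already exist with three different oxygen substituents and the geranyl group next to the free hydroxyl, which is exactly the problem the chosen key step solves. The phenol is 2,6-disubstituted and a poor nucleophile for the allyl–iridium intermediate. A6 holds four trisubstituted alkenes that can enter metathesis, and enol ethers tend to give unreactive alkoxycarbene complexes. A5 is a 2H-chromene and can lose its C2 configuration by electrocyclic opening of the pyran ring. The final MOM removal needs acid next to an allyl aryl ether.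
- Comparison: the stereocontrol is elegant, but the route presupposes ring A and sends the most sensitive groups through metathesis. The chosen route builds ring A and introduces the geranyl ether last.

Key step: step 12

Assumption: diene 3 is purchased (it is otherwise available from methyl acetoacetate by two successive silylations).
Remark: compounds 7–9, 13–15 and 24–31 are mixtures of epimers at centres that steps 12 and 16 erase; the carbinol carbon that becomes C2 is uniform throughout.

## Route

Step 1
Reactants: 1 4-hydroxybenzaldehyde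
Product: 2 4-(TIPSO)benzaldehyde
Conditions: TIPSCl, imidazole, DMF, rt
Reagents that add atoms: triisopropylsilyl chloride, CC(C)[Si](Cl)(C(C)C)C(C)C
Why: Standard silylation of a phenol; TIPS is chosen for ring B because an aryl TIPS ether, unlike an aryl TBS ether, should survive the hydroxide of step 6, and it leaves together with the ring A silyl ethers in step 17.

Step 2
Reactants: 2 4-(TIPSO)benzaldehyde; 3 1-methoxy-1,3-bis(TMSO)buta-1,3-diene
Product: 5 methyl (5R)-5-hydroxy-3-oxo-5-[4-(TIPSO)phenyl]pentanoate, via bis(trimethylsilyl) aldol adduct 4 (not isolated)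
Conditions: Ti(OiPr)4 (10 mol %), (R)-BINOL (10 mol %), 4 Å MS, THF, −78 °C → rt; then TFA, THF, 0 °C
Reagents that add atoms: none
Why: Catalytic asymmetric vinylogous Mukaiyama aldol of an acetoacetate dienolate equivalent; the BINOL–titanium complex shields one face of the bound aldehyde, and the (R)-ligand is expected to send the diene to the Re face, which gives the (5R)-carbinol (the later C2 before inversion); the sense of induction is to be confirmed by Mosher ester analysis and the (S)-ligand used if it proves opposite. Brief TFA treatment removes both TMS groups of 4 and leaves the aryl TIPS ether.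

Step 3
Reactants: 5 methyl (5R)-5-hydroxy-3-oxo-5-[4-(TIPSO)phenyl]pentanoate
Product: 6 methyl (5R)-3-oxo-5-(TESO)-5-[4-(TIPSO)phenyl]pentanoate
Conditions: TESCl, imidazole, DMF, 0 °C
Reagents that add atoms: triethylsilyl chloride, CC[Si](Cl)(CC)CC
Why: Silylation of the only hydroxyl while C3 is still a ketone; this is what distinguishes the two oxygens of the later 1,3-diol.

Step 4
Reactants: 6 methyl (5R)-3-oxo-5-(TESO)-5-[4-(TIPSO)phenyl]pentanoate
Product: 7 methyl (3RS,5R)-3-hydroxy-5-(TESO)-5-[4-(TIPSO)phenyl]pentanoate
Conditions: NaBH4, MeOH, −20 → 0 °C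
Reagents that add atoms: none
Why: Borohydride reduces the ketone of a β-keto ester much faster than the ester; no selectivity at C3 is needed because this centre becomes the C4 carbonyl in step 16.

Step 5
Reactants: 7 methyl (3RS,5R)-3-hydroxy-5-(TESO)-5-[4-(TIPSO)phenyl]pentanoate
Product: 8 methyl (3RS,5R)-3-(TBSO)-5-(TESO)-5-[4-(TIPSO)phenyl]pentanoate
Conditions: TBSOTf, 2,6-lutidine, CH2Cl2, −78 °C
Reagents that add atoms: tert-butyldimethylsilyl trifluoromethanesulfonate, CC(C)(C)[Si](C)(C)OS(=O)(=O)C(F)(F)F
Why: Silyl triflate with a hindered base silylates the secondary β-hydroxy ester at low temperature without touching the TES ether; TBS is chosen because it outlasts TES in step 13 and is a poor leaving group in the ketene-forming step.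

Step 6
Reactants: 8 methyl (3RS,5R)-3-(TBSO)-5-(TESO)-5-[4-(TIPSO)phenyl]pentanoate
Product: 9 (3RS,5R)-3-(TBSO)-5-(TESO)-5-[4-(TIPSO)phenyl]pentanoic acid
Conditions: LiOH·H2O, THF/MeOH/H2O, 0 °C → rt; then dilute HCl to pH 4–5, 0 °C
Reagents that add atoms: lithium hydroxide, [Li+].[OH-]
Why: Saponification of an unhindered methyl ester; alkyl TES and TBS ethers are base-stable, the aryl TIPS ether is slow to react with hydroxide at this temperature, and acidification only to pH 4–5 in the cold spares the TES ether.

Step 7
Reactants: 10 lithium acetylide–ethylenediamine complex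
Product: 12 (triisopropylsilyloxy)ethyne, via lithium ethynolate 11 (not isolated)
Conditions: t-BuOOH, LiN(SiMe3)2, THF, −78 °C; then 10, −78 → 0 °C; then TIPSCl, −78 °C → rt
Reagents that add atoms: tert-butyl hydroperoxide, CC(C)(C)OO; triisopropylsilyl chloride, CC(C)[Si](Cl)(C(C)C)C(C)C
Why: Julia-type oxidation of an acetylide: the carbanion attacks the lithiated oxygen of lithium tert-butyl peroxide and gives ynolate 11, which the bulky silyl chloride traps on oxygen (small silyl chlorides give silylketenes by C-silylation). The diamine complex is used because uncomplexed monolithium acetylide disproportionates on warming.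

Step 8
Reactants: 9 (3RS,5R)-3-(TBSO)-5-(TESO)-5-[4-(TIPSO)phenyl]pentanoic acid; 12 (triisopropylsilyloxy)ethyne
Product: 15 4-[(1RS,3R)-1-(TBSO)-3-(TESO)-3-[4-(TIPSO)phenyl]propyl]-3-(TIPSO)cyclobut-2-en-1-one, via acid chloride 13 (not isolated), via aldoketene 14 (not isolated)
Conditions: 1-chloro-N,N,2-trimethylprop-1-en-1-amine, CH2Cl2, 0 °C → rt; then slow addition to 12 (3 equiv), Et3N, CH2Cl2, rt
Reagents that add atoms: none
Why: The chloroenamine gives acid chloride 13 without free HCl, so the TES ether survives; triethylamine dehydrochlorinates 13 to ketene 14, which the excess ynol ether intercepts in a [2+2] cycloaddition (the ketene–alkoxyacetylene route to 3-alkoxycyclobutenones) before it dimerises, slow addition keeping its concentration low. The unsubstituted alkyne carbon bonds to the ketene carbonyl carbon, so the silyloxy group ends on C3 and the side chain on the sp3 carbon C4; the ring stereocenter forms without control and is erased in step 12.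

Step 9
Reactants: 16 ethynyltrimethylsilane; 17 geranyl bromide
Product: 19 [(4E)-5,9-dimethyldeca-4,8-dien-1-yn-1-yl]trimethylsilane, via alkynylmagnesium bromide 18 (not isolated)
Conditions: EtMgBr, THF, 0 °C → rt; then CuBr·SMe2 (5 mol %), 17, 0 → 50 °C
Reagents that add atoms: none
Why: Copper-catalysed coupling of an alkynyl Grignard reagent with a primary allylic bromide proceeds at the primary carbon and keeps the (E)-alkene; the silyl group prevents double alkylation of acetylene.

Step 10
Reactants: 19 [(4E)-5,9-dimethyldeca-4,8-dien-1-yn-1-yl]trimethylsilane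
Product: 20 (4E)-5,9-dimethyldeca-4,8-dien-1-yne
Conditions: K2CO3, MeOH, rt
Reagents that add atoms: none
Why: Methanolysis of the alkynyl C–Si bond; carbonate in methanol is too weak a base to isomerise the skipped enyne.

Step 11
Reactants: 20 (4E)-5,9-dimethyldeca-4,8-dien-1-yne
Product: 23 {[(4E)-5,9-dimethyldeca-4,8-dien-1-yn-1-yl]oxy}triisopropylsilane, via lithium acetylide 21 (not isolated), via lithium ynolate 22 (not isolated)
Conditions: n-BuLi, THF, −78 °C; then t-BuOOLi (from t-BuOOH, LiN(SiMe3)2), −78 → 0 °C; then TIPSOTf, −78 → 0 °C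
Reagents that add atoms: tert-butyl hydroperoxide, CC(C)(C)OO; triisopropylsilyl trifluoromethanesulfonate, CC(C)[Si](OS(=O)(=O)C(F)(F)F)(C(C)C)C(C)C
Why: Julia-type oxidation of the terminal acetylide to ynolate 22 and O-silylation with a bulky silyl triflate, the usual access to 1-silyloxy-1-alkynes; one equivalent of base at −78 °C removes only the acetylenic proton, and the peroxide anion does not epoxidise unactivated trisubstituted alkenes.

Step 12
Reactants: 15 4-[(1RS,3R)-1-(TBSO)-3-(TESO)-3-[4-(TIPSO)phenyl]propyl]-3-(TIPSO)cyclobut-2-en-1-one; 23 {[(4E)-5,9-dimethyldeca-4,8-dien-1-yn-1-yl]oxy}triisopropylsilane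
Product: 28 2-geranyl-6-[(1RS,3R)-1-(TBSO)-3-(TESO)-3-[4-(TIPSO)phenyl]propyl]-3,5-bis(TIPSO)phenol, via siloxy vinylketene 24 (not isolated), via 4-alkenylcyclobutenone 25 (not isolated), via dienylketene 26 (not isolated), via cyclohexadienone 27 (not isolated)
Conditions: 23 (1.5 equiv), toluene, 90–110 °C, sealed tube
Reagents that add atoms: none
Why: Proposed new method: heating should open cyclobutenone 15 by four-electron electrocyclic cleavage of C8a–C4a to vinylketene 24, whose ketene unit undergoes [2+2] cycloaddition with the electron-rich alkyne 23, the nucleophilic geranyl-bearing alkyne carbon bonding to the ketene carbonyl carbon (C8–C8a) and the silyloxy-bearing carbon to the ketene α-carbon (C6–C7) to give 25; a second four-electron opening (C8a–C6) gives dienylketene 26, thermal disrotatory six-electron electrocyclization re-forms C8a–C4a and closes ring A as cyclohexadienone 27, and shift of the C4a hydrogen to oxygen gives phenol 28. The closest known reaction type is the Danheiser benzannulation of cyclobutenones with siloxyalkynes, which gives resorcinol monosilyl ethers; new here is a 3-silyloxy-4-alkylcyclobutenone as the vinylketene source, which should give a phloroglucinol whose three oxygens are all different. Ring A closes by electrocyclization of a dienylketene whose central C6=C7 bond holds the two ends cis; if the alkenyl group of 25 rotates outward on opening, reversible reclosure to 25 corrects it. No stereocenter is formed: the ring carbon of 15 and the transient sp3 C4a of 27 are erased on aromatisation, the TBSO-bearing carbon is carried as an epimer mixture, and the (R)-carbinol is three bonds from the reacting system and is not touched. The step needs regiochemistry in the ketene–alkyne union, which the polarisation of the siloxyalkyne secures, and chemoselectivity for the ynol ether over the trisubstituted alkenes, which its much higher nucleophilicity toward ketenes secures. Aromatisation requires a hydrogen on C4a, which the 4-monosubstituted cyclobutenone provides, and the neutral thermal conditions should leave all five silyl ethers in place.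

Step 13
Reactants: 28 2-geranyl-6-[(1RS,3R)-1-(TBSO)-3-(TESO)-3-[4-(TIPSO)phenyl]propyl]-3,5-bis(TIPSO)phenol
Product: 29 2-geranyl-6-[(1RS,3R)-1-(TBSO)-3-hydroxy-3-[4-(TIPSO)phenyl]propyl]-3,5-bis(TIPSO)phenol
Conditions: HF·pyridine, pyridine, THF, 0 °C
Reagents that add atoms: none
Why: Pyridine-buffered HF cleaves a secondary TES ether far faster than a secondary TBS ether, and aryl silyl ethers, which fall to basic fluoride, resist this acidic reagent; the buffer keeps the medium too weakly acidic to ionise the electron-rich benzylic C4–O bond.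

Step 14
Reactants: 29 2-geranyl-6-[(1RS,3R)-1-(TBSO)-3-hydroxy-3-[4-(TIPSO)phenyl]propyl]-3,5-bis(TIPSO)phenol
Product: 30 (2S,4RS)-4-(TBSO)-8-geranyl-5,7-bis(TIPSO)-2-[4-(TIPSO)phenyl]chromane
Conditions: PPh3, DIAD, toluene, 0 °C → rt
Reagents that add atoms: none
Why: Intramolecular Mitsunobu etherification: the only phenol (on C8a) displaces the oxyphosphonium of the secondary benzylic alcohol in a 6-exo-tet closure with inversion, so the (R)-carbinol gives (2S). C4 is a silyl-protected carbinol, so neither β-elimination nor enolisation can compete, and the non-polar solvent and low temperature disfavour ionisation of the para-silyloxybenzylic centre.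

Step 15
Reactants: 30 (2S,4RS)-4-(TBSO)-8-geranyl-5,7-bis(TIPSO)-2-[4-(TIPSO)phenyl]chromane
Product: 31 (2S,4RS)-8-geranyl-5,7-bis(TIPSO)-2-[4-(TIPSO)phenyl]chroman-4-ol
Conditions: HF·pyridine, THF, 0 °C → rt
Reagents that add atoms: none
Why: Acidic fluoride removes alkyl silyl ethers in preference to aryl silyl ethers, and TIPS is the most resistant of the common aryl silyl groups; both C4 epimers are carried on.

Step 16
Reactants: 31 (2S,4RS)-8-geranyl-5,7-bis(TIPSO)-2-[4-(TIPSO)phenyl]chroman-4-ol
Product: 32 (2S)-8-geranyl-5,7-bis(TIPSO)-2-[4-(TIPSO)phenyl]chroman-4-one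
Conditions: Dess–Martin periodinane, pyridine, CH2Cl2, 0 °C → rt
Reagents that add atoms: none
Why: Dess–Martin oxidation of a secondary benzylic alcohol; both epimers converge on one ketone, alkenes and silyl ethers are inert, and the non-basic conditions avoid retro-oxa-Michael opening of ring C.

Step 17
Reactants: 32 (2S)-8-geranyl-5,7-bis(TIPSO)-2-[4-(TIPSO)phenyl]chroman-4-one
Product: 33 (2S)-8-geranyl-5,7-dihydroxy-2-(4-hydroxyphenyl)chroman-4-one
Conditions: TBAF, AcOH, THF, 0 °C
Reagents that add atoms: none
Why: Fluoride cleaves aryl silyl ethers readily; acetic acid protonates the phenoxides as they form, so that the basicity that would open ring C and racemise C2 does not build up.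

Step 18
Reactants: 33 (2S)-8-geranyl-5,7-dihydroxy-2-(4-hydroxyphenyl)chroman-4-one; 34 geraniol
Product: 35 (2S)-8-geranyl-7-(geranyloxy)-5-hydroxy-2-(4-hydroxyphenyl)chroman-4-one
Conditions: 34 (1.1 equiv), PPh3, DIAD, THF, 0 °C
Reagents that add atoms: none
Why: Mitsunobu etherification selects the most acidic phenol: O7–H is para to the carbonyl, O5–H is chelated to the carbonyl and inert, and O4′–H is an ordinary, less acidic phenol. The primary allylic oxyphosphonium is attacked at C1, which keeps the (E)-alkene, and the neutral conditions preserve C2.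

## Compound list

1 | 4-hydroxybenzaldehyde | O=Cc1ccc(O)cc1 | starting material
2 | 4-(TIPSO)benzaldehyde | O=Cc1ccc(O[Si](C(C)C)(C(C)C)C(C)C)cc1 | intermediate
3 | 1-methoxy-1,3-bis(TMSO)buta-1,3-diene | C=C(O[Si](C)(C)C)C=C(OC)O[Si](C)(C)C | starting material
4 | methyl (5R)-3,5-bis(TMSO)-5-[4-(TIPSO)phenyl]pent-2-enoate | COC(=O)C=C(O[Si](C)(C)C)C[C@@H](O[Si](C)(C)C)c1ccc(O[Si](C(C)C)(C(C)C)C(C)C)cc1 | intermediate
5 | methyl (5R)-5-hydroxy-3-oxo-5-[4-(TIPSO)phenyl]pentanoate | COC(=O)CC(=O)C[C@@H](O)c1ccc(O[Si](C(C)C)(C(C)C)C(C)C)cc1 | intermediate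
6 | methyl (5R)-3-oxo-5-(TESO)-5-[4-(TIPSO)phenyl]pentanoate | COC(=O)CC(=O)C[C@@H](O[Si](CC)(CC)CC)c1ccc(O[Si](C(C)C)(C(C)C)C(C)C)cc1 | intermediate
7 | methyl (3RS,5R)-3-hydroxy-5-(TESO)-5-[4-(TIPSO)phenyl]pentanoate | COC(=O)CC(O)C[C@@H](O[Si](CC)(CC)CC)c1ccc(O[Si](C(C)C)(C(C)C)C(C)C)cc1 | intermediate
8 | methyl (3RS,5R)-3-(TBSO)-5-(TESO)-5-[4-(TIPSO)phenyl]pentanoate | COC(=O)CC(O[Si](C)(C)C(C)(C)C)C[C@@H](O[Si](CC)(CC)CC)c1ccc(O[Si](C(C)C)(C(C)C)C(C)C)cc1 | intermediate
9 | (3RS,5R)-3-(TBSO)-5-(TESO)-5-[4-(TIPSO)phenyl]pentanoic acid | OC(=O)CC(O[Si](C)(C)C(C)(C)C)C[C@@H](O[Si](CC)(CC)CC)c1ccc(O[Si](C(C)C)(C(C)C)C(C)C)cc1 | intermediate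
10 | lithium acetylide–ethylenediamine complex | [Li+].[C-]#C.NCCN | starting material
11 | lithium ethynolate | [Li+].[O-]C#C | intermediate
12 | (triisopropylsilyloxy)ethyne | C#CO[Si](C(C)C)(C(C)C)C(C)C | intermediate
13 | (3RS,5R)-3-(TBSO)-5-(TESO)-5-[4-(TIPSO)phenyl]pentanoyl chloride | ClC(=O)CC(O[Si](C)(C)C(C)(C)C)C[C@@H](O[Si](CC)(CC)CC)c1ccc(O[Si](C(C)C)(C(C)C)C(C)C)cc1 | intermediate
14 | (3RS,5R)-3-(TBSO)-5-(TESO)-5-[4-(TIPSO)phenyl]pent-1-en-1-one | O=C=CC(O[Si](C)(C)C(C)(C)C)C[C@@H](O[Si](CC)(CC)CC)c1ccc(O[Si](C(C)C)(C(C)C)C(C)C)cc1 | intermediate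
15 | 4-[(1RS,3R)-1-(TBSO)-3-(TESO)-3-[4-(TIPSO)phenyl]propyl]-3-(TIPSO)cyclobut-2-en-1-one | CC(C)[Si](C(C)C)(C(C)C)OC1=CC(=O)C1C(O[Si](C)(C)C(C)(C)C)C[C@@H](O[Si](CC)(CC)CC)c1ccc(O[Si](C(C)C)(C(C)C)C(C)C)cc1 | intermediate
16 | ethynyltrimethylsilane | C#C[Si](C)(C)C | starting material
17 | geranyl bromide, (2E)-1-bromo-3,7-dimethylocta-2,6-diene | CC(C)=CCC/C(C)=C/CBr | starting material
18 | [(trimethylsilyl)ethynyl]magnesium bromide | C[Si](C)(C)C#C[Mg]Br | intermediate
19 | [(4E)-5,9-dimethyldeca-4,8-dien-1-yn-1-yl]trimethylsilane | CC(C)=CCC/C(C)=C/CC#C[Si](C)(C)C | intermediate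
20 | (4E)-5,9-dimethyldeca-4,8-dien-1-yne | CC(C)=CCC/C(C)=C/CC#C | intermediate
21 | [(4E)-5,9-dimethyldeca-4,8-dien-1-yn-1-yl]lithium | CC(C)=CCC/C(C)=C/CC#C[Li] | intermediate
22 | lithium (4E)-5,9-dimethyldeca-4,8-dien-1-yn-1-olate | CC(C)=CCC/C(C)=C/CC#C[O-].[Li+] | intermediate
23 | {[(4E)-5,9-dimethyldeca-4,8-dien-1-yn-1-yl]oxy}triisopropylsilane | CC(C)=CCC/C(C)=C/CC#CO[Si](C(C)C)(C(C)C)C(C)C | intermediate
24 | (5RS,7R)-5-(TBSO)-7-(TESO)-3-(TIPSO)-7-[4-(TIPSO)phenyl]hepta-1,3-dien-1-one | O=C=CC(O[Si](C(C)C)(C(C)C)C(C)C)=CC(O[Si](C)(C)C(C)(C)C)C[C@@H](O[Si](CC)(CC)CC)c1ccc(O[Si](C(C)C)(C(C)C)C(C)C)cc1 | intermediate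
25 | 2-geranyl-3-(TIPSO)-4-[(3RS,5R)-3-(TBSO)-5-(TESO)-1-(TIPSO)-5-[4-(TIPSO)phenyl]pent-1-en-1-yl]cyclobut-2-en-1-one | O=C1C(C/C=C(\C)CCC=C(C)C)=C(O[Si](C(C)C)(C(C)C)C(C)C)C1C(O[Si](C(C)C)(C(C)C)C(C)C)=CC(O[Si](C)(C)C(C)(C)C)C[C@@H](O[Si](CC)(CC)CC)c1ccc(O[Si](C(C)C)(C(C)C)C(C)C)cc1 | intermediate
26 | (7RS,9R)-2-geranyl-7-(TBSO)-9-(TESO)-3,5-bis(TIPSO)-9-[4-(TIPSO)phenyl]nona-1,3,5-trien-1-one | O=C=C(C/C=C(\C)CCC=C(C)C)C(O[Si](C(C)C)(C(C)C)C(C)C)=CC(O[Si](C(C)C)(C(C)C)C(C)C)=CC(O[Si](C)(C)C(C)(C)C)C[C@@H](O[Si](CC)(CC)CC)c1ccc(O[Si](C(C)C)(C(C)C)C(C)C)cc1 | intermediate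
27 | 2-geranyl-6-[(1RS,3R)-1-(TBSO)-3-(TESO)-3-[4-(TIPSO)phenyl]propyl]-3,5-bis(TIPSO)cyclohexa-2,4-dien-1-one | O=C1C(C/C=C(\C)CCC=C(C)C)=C(O[Si](C(C)C)(C(C)C)C(C)C)C=C(O[Si](C(C)C)(C(C)C)C(C)C)C1C(O[Si](C)(C)C(C)(C)C)C[C@@H](O[Si](CC)(CC)CC)c1ccc(O[Si](C(C)C)(C(C)C)C(C)C)cc1 | intermediate
28 | 2-geranyl-6-[(1RS,3R)-1-(TBSO)-3-(TESO)-3-[4-(TIPSO)phenyl]propyl]-3,5-bis(TIPSO)phenol | Oc1c(C/C=C(\C)CCC=C(C)C)c(O[Si](C(C)C)(C(C)C)C(C)C)cc(O[Si](C(C)C)(C(C)C)C(C)C)c1C(O[Si](C)(C)C(C)(C)C)C[C@@H](O[Si](CC)(CC)CC)c1ccc(O[Si](C(C)C)(C(C)C)C(C)C)cc1 | intermediate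
29 | 2-geranyl-6-[(1RS,3R)-1-(TBSO)-3-hydroxy-3-[4-(TIPSO)phenyl]propyl]-3,5-bis(TIPSO)phenol | Oc1c(C/C=C(\C)CCC=C(C)C)c(O[Si](C(C)C)(C(C)C)C(C)C)cc(O[Si](C(C)C)(C(C)C)C(C)C)c1C(O[Si](C)(C)C(C)(C)C)C[C@@H](O)c1ccc(O[Si](C(C)C)(C(C)C)C(C)C)cc1 | intermediate
30 | (2S,4RS)-4-(TBSO)-8-geranyl-5,7-bis(TIPSO)-2-[4-(TIPSO)phenyl]chromane | CC(C)[Si](C(C)C)(C(C)C)Oc1cc(O[Si](C(C)C)(C(C)C)C(C)C)c2c(c1C/C=C(\C)CCC=C(C)C)O[C@H](c1ccc(O[Si](C(C)C)(C(C)C)C(C)C)cc1)CC2O[Si](C)(C)C(C)(C)C | intermediate
31 | (2S,4RS)-8-geranyl-5,7-bis(TIPSO)-2-[4-(TIPSO)phenyl]chroman-4-ol | CC(C)[Si](C(C)C)(C(C)C)Oc1cc(O[Si](C(C)C)(C(C)C)C(C)C)c2c(c1C/C=C(\C)CCC=C(C)C)O[C@H](c1ccc(O[Si](C(C)C)(C(C)C)C(C)C)cc1)CC2O | intermediate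
32 | (2S)-8-geranyl-5,7-bis(TIPSO)-2-[4-(TIPSO)phenyl]chroman-4-one | CC(C)[Si](C(C)C)(C(C)C)Oc1cc(O[Si](C(C)C)(C(C)C)C(C)C)c2c(c1C/C=C(\C)CCC=C(C)C)O[C@H](c1ccc(O[Si](C(C)C)(C(C)C)C(C)C)cc1)CC2=O | intermediate
33 | (2S)-8-geranyl-5,7-dihydroxy-2-(4-hydroxyphenyl)chroman-4-one | Oc1cc(O)c2c(c1C/C=C(\C)CCC=C(C)C)O[C@H](c1ccc(O)cc1)CC2=O | intermediate
34 | geraniol, (2E)-3,7-dimethylocta-2,6-dien-1-ol | CC(C)=CCC/C(C)=C/CO | starting material
35 | (2S)-8-geranyl-7-(geranyloxy)-5-hydroxy-2-(4-hydroxyphenyl)chroman-4-one | CC(C)=CCC/C(C)=C/COc1cc(O)c2c(c1C/C=C(\C)CCC=C(C)C)O[C@H](c1ccc(O)cc1)CC2=O | target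

## Step count and least certain steps

Total step count: 18. Longest linear sequence: 14 steps (1 → 2 → 5 → 6 → 7 → 8 → 9 → 15 → 28 → 29 → 30 → 31 → 32 → 33 → 35, steps 1–6, 8 and 12–18).

**Step 12 (key step, proposed new method).** The vinylogous-ester character of the 3-silyloxycyclobutenone may raise the barrier to ring opening above the temperature at which the siloxyalkyne is stable, so that silyl migration in the alkyne to a silylketene, or its slow decomposition, outruns the cycloaddition. The vinylketene may also be consumed by acylating the product phenol or by dimerising, and prolonged heating may cause loss of silanol from the benzylic silyl ether next to the new phenol.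

The fallback uses known reaction types only. It sets out from geranyl bromide 17 and 4-hydroxybenzaldehyde 1 and comes back at 33.
- Commercial 2,4,6-trihydroxyacetophenone is C-alkylated with 17 in aqueous KOH to 3-geranyl-2,4,6-trihydroxyacetophenone F1; the symmetry of the phenol makes the position unambiguous.
- Two equivalents of MOMCl with i-Pr2NEt etherify the hydroxyl para to the acetyl group and the less hindered ortho hydroxyl and leave the chelated hydroxyl between the acetyl and geranyl groups, giving 3-geranyl-2-hydroxy-4,6-bis(MOMO)acetophenone F2. This assignment is to be confirmed by HMBC.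
- Aldehyde 1 is converted with MOMCl into 4-(MOMO)benzaldehyde F3.
- Claisen–Schmidt condensation of F2 and F3 (KOH, EtOH) gives the chalcone (E)-1-[3-geranyl-2-hydroxy-4,6-bis(MOMO)phenyl]-3-[4-(MOMO)phenyl]prop-2-en-1-one F4.
- NaOAc in refluxing EtOH closes F4 through its only free hydroxyl to racemic 8-geranyl-5,7-bis(MOMO)-2-[4-(MOMO)phenyl]chroman-4-one F5.
- Kinetic resolution by asymmetric transfer hydrogenation (Cp*RhCl[TsDPEN], HCO2H/Et3N, using the catalyst enantiomer that reduces the (2R)-ketone) leaves the (2S)-flavanone F6, identical with A1. The (2R)-ketone is converted into the cis-alcohol (2R,4R)-8-geranyl-5,7-bis(MOMO)-2-[4-(MOMO)phenyl]chroman-4-ol F7, which is separated.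
- HCl in MeOH removes the three MOM groups of F6 to give 33.

The price is a low-yielding C-alkylation, regiocontrol that rests on a steric preference in the protection step, and a resolution that discards half of the material.

**Step 7.** The parent acetylide may react too slowly with the peroxide as a poorly soluble complex or disproportionate, and the small ynolate may be partly silylated on carbon or lost through volatility and hydrolysis during isolation. The fallback sets out from ethynyltrimethylsilane 16 and comes back at 12. The stable lithium acetylide of 16 (n-BuLi) is oxidised with t-BuOOLi and O-silylated with TIPSOTf to trimethyl{[(triisopropylsilyl)oxy]ethynyl}silane F8, and K2CO3 in MeOH at 0 °C removes the carbon-bound silyl group to give 12.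

**Step 14.** The para-silyloxybenzylic oxyphosphonium may ionise before the hindered 2,6-disubstituted phenol attacks. That would mean partial loss of configuration at C2 and elimination toward the styrene, and a slow closure would allow alkylation of the reduced azodicarboxylate. The fallback sets out from flavanone 32 of eroded enantiomeric purity and comes back at enantiopure 32. It replaces stereospecific substitution by resolution: asymmetric transfer hydrogenation with Cp*RhCl[TsDPEN] and HCO2H/Et3N reduces the (2R)-enantiomer to (2R,4R)-8-geranyl-5,7-bis(TIPSO)-2-[4-(TIPSO)phenyl]chroman-4-ol F9, which is removed by chromatography.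

**Step 15.** Cleavage of the hindered secondary TBS ether may be slow enough for aryl TIPS ethers to start to fall, and the acid may ionise the electron-rich C4 position and cause elimination across C3–C4. The fallback sets out from 30 and comes back at 31. Excess TBAF in THF removes all four silyl groups to give (2S,4RS)-8-geranyl-2-(4-hydroxyphenyl)chromane-4,5,7-triol F10. TIPSCl (3.3 equiv) and imidazole in DMF then re-silylate the three phenols, which react far faster than the hindered secondary benzylic alcohol, to give 31.

**Step 18.** Etherification may also occur at the 4′-hydroxyl (mono- and bis-alkylation), and attack at C3 of the allylic system would give the tertiary allylic ether. The fallback sets out from 32 and comes back at 35, replacing acidity control by protecting-group control.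
- Two equivalents of acetic-acid-buffered TBAF at −20 °C should cleave the silyl ethers on O5 and O7, which are vinylogous silyl esters of the C4 carbonyl, before the ring B ether, giving (2S)-8-geranyl-5,7-dihydroxy-2-[4-(TIPSO)phenyl]chroman-4-one F11, identical with A3.
- Mitsunobu reaction of F11 with 34 then has only one reactive hydroxyl and gives (2S)-8-geranyl-7-(geranyloxy)-5-hydroxy-2-[4-(TIPSO)phenyl]chroman-4-one F12.
- TBAF/AcOH frees the 4′-hydroxyl of F12 to give 35.

## Further compounds

F1 | step 12 | 1-(3-geranyl-2,4,6-trihydroxyphenyl)ethan-1-one | CC(=O)c1c(O)cc(O)c(C/C=C(\C)CCC=C(C)C)c1O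
F2 | step 12 | 1-[3-geranyl-2-hydroxy-4,6-bis(MOMO)phenyl]ethan-1-one | CC(=O)c1c(OCOC)cc(OCOC)c(C/C=C(\C)CCC=C(C)C)c1O
F3 | step 12 | 4-(MOMO)benzaldehyde | COCOc1ccc(C=O)cc1
F4 | step 12 | (E)-1-[3-geranyl-2-hydroxy-4,6-bis(MOMO)phenyl]-3-[4-(MOMO)phenyl]prop-2-en-1-one | COCOc1ccc(/C=C/C(=O)c2c(OCOC)cc(OCOC)c(C/C=C(\C)CCC=C(C)C)c2O)cc1
F5 | step 12 | racemic 8-geranyl-5,7-bis(MOMO)-2-[4-(MOMO)phenyl]chroman-4-one | COCOc1cc(OCOC)c2c(c1C/C=C(\C)CCC=C(C)C)OC(c1ccc(OCOC)cc1)CC2=O
F6 | step 12 | (2S)-8-geranyl-5,7-bis(MOMO)-2-[4-(MOMO)phenyl]chroman-4-one | COCOc1cc(OCOC)c2c(c1C/C=C(\C)CCC=C(C)C)O[C@H](c1ccc(OCOC)cc1)CC2=O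
F7 | step 12 | (2R,4R)-8-geranyl-5,7-bis(MOMO)-2-[4-(MOMO)phenyl]chroman-4-ol | COCOc1cc(OCOC)c2c(c1C/C=C(\C)CCC=C(C)C)O[C@@H](c1ccc(OCOC)cc1)C[C@H]2O
F8 | step 7 | trimethyl{[(triisopropylsilyl)oxy]ethynyl}silane | C[Si](C)(C)C#CO[Si](C(C)C)(C(C)C)C(C)C
F9 | step 14 | (2R,4R)-8-geranyl-5,7-bis(TIPSO)-2-[4-(TIPSO)phenyl]chroman-4-ol | CC(C)[Si](C(C)C)(C(C)C)Oc1cc(O[Si](C(C)C)(C(C)C)C(C)C)c2c(c1C/C=C(\C)CCC=C(C)C)O[C@@H](c1ccc(O[Si](C(C)C)(C(C)C)C(C)C)cc1)C[C@H]2O
F10 | step 15 | (2S,4RS)-8-geranyl-2-(4-hydroxyphenyl)chromane-4,5,7-triol | Oc1cc(O)c2c(c1C/C=C(\C)CCC=C(C)C)O[C@H](c1ccc(O)cc1)CC2O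
F11 | step 18 | (2S)-8-geranyl-5,7-dihydroxy-2-[4-(TIPSO)phenyl]chroman-4-one | Oc1cc(O)c2c(c1C/C=C(\C)CCC=C(C)C)O[C@H](c1ccc(O[Si](C(C)C)(C(C)C)C(C)C)cc1)CC2=O
F12 | step 18 | (2S)-8-geranyl-7-(geranyloxy)-5-hydroxy-2-[4-(TIPSO)phenyl]chroman-4-one | CC(C)=CCC/C(C)=C/COc1cc(O)c2c(c1C/C=C(\C)CCC=C(C)C)O[C@H](c1ccc(O[Si](C(C)C)(C(C)C)C(C)C)cc1)CC2=O
A1 | alternative 1 | (2S)-8-geranyl-5,7-bis(MOMO)-2-[4-(MOMO)phenyl]chroman-4-one | COCOc1cc(OCOC)c2c(c1C/C=C(\C)CCC=C(C)C)O[C@H](c1ccc(OCOC)cc1)CC2=O
A2 | alternative 1 | (3S)-1-[2-fluoro-3-geranyl-4,6-bis(MOMO)phenyl]-3-hydroxy-3-[4-(MOMO)phenyl]propan-1-one | COCOc1cc(OCOC)c(C(=O)C[C@H](O)c2ccc(OCOC)cc2)c(F)c1C/C=C(\C)CCC=C(C)C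
A3 | alternative 2 | (2S)-8-geranyl-5,7-dihydroxy-2-[4-(TIPSO)phenyl]chroman-4-one | Oc1cc(O)c2c(c1C/C=C(\C)CCC=C(C)C)O[C@H](c1ccc(O[Si](C(C)C)(C(C)C)C(C)C)cc1)CC2=O
A4 | alternative 2 | methyl (6E)-7,11-dimethyl-3-oxo-4-[(2S)-4-oxo-2-[4-(TIPSO)phenyl]-3,4-dihydro-2H-pyran-6-yl]dodeca-6,10-dienoate | COC(=O)CC(=O)C(C/C=C(\C)CCC=C(C)C)C1=CC(=O)C[C@@H](c2ccc(O[Si](C(C)C)(C(C)C)C(C)C)cc2)O1
A5 | alternative 3 | (2S)-4-(TBSO)-2-[4-(TBSO)phenyl]-8-geranyl-7-(geranyloxy)-5-(MOMO)-2H-chromene | CC(C)=CCC/C(C)=C/COc1cc(OCOC)c2c(c1C/C=C(\C)CCC=C(C)C)O[C@H](c1ccc(O[Si](C)(C)C(C)(C)C)cc1)C=C2O[Si](C)(C)C(C)(C)C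
A6 | alternative 3 | tert-butyl({1-[2-({(1S)-1-[4-(TBSO)phenyl]prop-2-en-1-yl}oxy)-3-geranyl-4-(geranyloxy)-6-(MOMO)phenyl]ethenyl}oxy)dimethylsilane | C=C(O[Si](C)(C)C(C)(C)C)c1c(OCOC)cc(OC/C=C(\C)CCC=C(C)C)c(C/C=C(\C)CCC=C(C)C)c1O[C@@H](C=C)c1ccc(O[Si](C)(C)C(C)(C)C)cc1
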